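The route opens ring A (the cyclopentene C11–C12=C13–C14–C15) at C11–C12 and C14–C15. A Danheiser [3+2] annulation joins methyl (E)-4-oxopent-2-enoate with an enantioenriched 1-silylbuta-1,2-diene: conjugate addition forges C14–C15, and the titanium enolate then closes ring A by bonding C11 to C12. The step exploits the doubly allylic C11, flanked by the exocyclic-methylene carbon C10 (held as an acetyl group) and the C12=C13 alkene (held as a vinylsilane), and sets the all-trans C11/C15/C14 array by axis-to-centre chirality transfer. Ring B is then grown from the two carbonyl groups by an allylboration that brings the complete side chain and a Nozaki–Hiyama–Kishi closure at C9–C10.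

Key step: step 3

Remark on labels: carbons are numbered along the chain of the target. C1 is the CH2 of the isopropenyl group, C3 the side-chain carbinol, C5 the acetoxy carbon and C6 the methyl-bearing carbon. Ring B (seven-membered) is C7–C8–C9–C10–C11–C15–C16, with C9 and C16 carbinols and C10 carrying the exocyclic CH2. Ring A (five-membered) is C11–C12=C13–C14–C15, with the methyl on C14. TBS is tert-butyldimethylsilyl, TES triethylsilyl, Bpin the pinacol boronate, and TRIP is 3,3'-bis(2,4,6-triisopropylphenyl)-1,1'-binaphthyl-2,2'-diyl hydrogen phosphate.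

Assumption: (R)-TRIP is taken to deliver the allyl group to the aldehyde face that gives (R)-1-phenylbut-3-en-1-ol from benzaldehyde. If the sense proves opposite, (S)-TRIP is used in steps 10 and 13.

Step 1
Reactants: 1 (R)-but-3-yn-2-ol
Product: 2 (R)-4-[tert-butyl(dimethyl)silyl]but-3-yn-2-ol
Conditions: n-BuLi (2.1 equiv), THF, −78 → 0 °C; t-BuMe2SiCl, −78 °C → rt
Reagents that add atoms: tert-butyl(chloro)dimethylsilane, CC(C)(C)[Si](C)(C)Cl
Why: C-silylation of the alkynide–alkoxide dianion, in which the acetylide carbon is the more reactive site toward the hindered chlorosilane; the carbinol centre is not touched.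

Step 2
Reactants: 2 (R)-4-[tert-butyl(dimethyl)silyl]but-3-yn-2-ol
Product: 5 (R)-1-[tert-butyl(dimethyl)silyl]buta-1,2-diene, via N-alkyl sulfonylhydrazine 3 (not isolated), via propargylic diazene 4 (not isolated)
Conditions: 2-nitrobenzenesulfonylhydrazide, PPh3, diethyl azodicarboxylate, THF, −15 °C → rt
Reagents that add atoms: none
Why: Myers allene synthesis: Mitsunobu displacement inverts the carbinol centre and the monoalkyl diazene loses N2 by a suprafacial retro-ene hydrogen shift, so the central chirality is relayed to the (R) allene axis.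

Step 3
Reactants: 5 (R)-1-[tert-butyl(dimethyl)silyl]buta-1,2-diene; 6 methyl (E)-4-oxopent-2-enoate
Product: 8 methyl (1S,2S,5R)-2-acetyl-4-[tert-butyl(dimethyl)silyl]-5-methylcyclopent-3-ene-1-carboxylate, via titanium enolate vinyl cation 7 (not isolated)
Conditions: TiCl4 (1.2 equiv), CH2Cl2, −78 °C
Reagents that add atoms: none
Why: Danheiser [3+2] annulation: the TiCl4-bound ketone directs C3 of the allenylsilane (C14) to the enone carbon beta to the ketone (C15), the beta-silyl vinyl cation 7 undergoes a 1,2-silyl shift, and the titanium enolate carbon C11 then attacks the cationic C12. The closest known reaction type is the annulation of allenylsilanes with acyclic (E)-enones, where a bulky silyl group on an allene without a C1 substituent suppresses loss of silicon from the cation. Ring A closes in a 5-(enolexo)-endo mode, the enolate carbon C11 bonding to the sp carbon C12 whose C12=C13 bond stays inside the new ring. C14 is set by anti SE2' attack (opposite to the C–Si bond) on the (R) allene axis; C15 by the approach that keeps the C14 methyl over H15 and away from the ester, which also selects the enone face; C11 by suprafacial addition across the (E)-alkene, which gives the trans C11/C15 relation that later becomes the trans ring fusion. The step needs attack beta to the ketone and not beta to the ester, which the stronger binding of TiCl4 to the ketone should secure, and it needs ring closure to outrun desilylation, which the tert-butyldimethylsilyl group should secure.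

Step 4
Reactants: 8 methyl (1S,2S,5R)-2-acetyl-4-[tert-butyl(dimethyl)silyl]-5-methylcyclopent-3-ene-1-carboxylate
Product: 9 methyl (1S,2S,5R)-4-[tert-butyl(dimethyl)silyl]-5-methyl-2-[1-(trifluoromethylsulfonyloxy)ethenyl]cyclopent-3-ene-1-carboxylate
Conditions: KN(SiMe3)2, PhNTf2, THF, −78 °C
Reagents that add atoms: N-phenylbis(trifluoromethanesulfonimide), O=S(=O)(N(c1ccccc1)S(=O)(=O)C(F)(F)F)C(F)(F)F
Why: kinetic deprotonation of the methyl ketone at the unhindered CH3 and O-triflation give the 2-triflyloxy-1-alkene that carries C10 and its future exocyclic CH2; no stereocentre is formed and C11 is not enolised.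

Step 5
Reactants: 9 methyl (1S,2S,5R)-4-[tert-butyl(dimethyl)silyl]-5-methyl-2-[1-(trifluoromethylsulfonyloxy)ethenyl]cyclopent-3-ene-1-carboxylate
Product: 10 methyl (1R,2R,5S)-5-methyl-2-[1-(trifluoromethylsulfonyloxy)ethenyl]cyclopent-3-ene-1-carboxylate
Conditions: CF3CO2H, CH2Cl2, 0 °C → rt
Reagents that add atoms: none
Why: ipso-protodesilylation of the vinylsilane (protonation at C13 gives the beta-silyl cation, which loses silicon) keeps the C12=C13 bond in place, and with the ketone masked as the enol triflate no enolisation can move the alkene into conjugation.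

Step 6
Reactants: 10 methyl (1R,2R,5S)-5-methyl-2-[1-(trifluoromethylsulfonyloxy)ethenyl]cyclopent-3-ene-1-carboxylate
Product: 11 (1R,2R,5S)-5-methyl-2-[1-(trifluoromethylsulfonyloxy)ethenyl]cyclopent-3-ene-1-carbaldehyde
Conditions: iBu2AlH (1.1 equiv), CH2Cl2, −78 °C; aqueous potassium sodium tartrate
Reagents that add atoms: none
Why: partial reduction of the methyl ester through the aluminium hemiacetal that is stable at low temperature; C15 is trans to both neighbours and so has no drive to epimerise.

Step 7
Reactants: 12 (R)-2-hydroxy-1,2,2-triphenylethyl acetate; 13 methacrolein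
Product: 14 (R)-2-hydroxy-1,2,2-triphenylethyl (3R)-3-hydroxy-4-methylpent-4-enoate
Conditions: LiN(iPr)2 (2.2 equiv), THF, −78 → 0 °C; MgBr2; methacrolein, −110 °C; aqueous NH4Cl
Reagents that add atoms: none
Why: acetate aldol addition of the doubly deprotonated chiral acetate, in which the magnesium enolate adds through a closed Zimmerman–Traxler transition state shielded by the triphenylglycol unit and should set the (R) carbinol C3.

Step 8
Reactants: 14 (R)-2-hydroxy-1,2,2-triphenylethyl (3R)-3-hydroxy-4-methylpent-4-enoate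
Product: 15 (R)-2-hydroxy-1,2,2-triphenylethyl (3R)-3-[tert-butyl(dimethyl)silyl]oxy-4-methylpent-4-enoate
Conditions: t-BuMe2SiCl, imidazole, DMF, rt
Reagents that add atoms: tert-butyl(chloro)dimethylsilane, CC(C)(C)[Si](C)(C)Cl
Why: silylation of the secondary alcohol only, the tertiary diphenylcarbinol being too hindered to react.

Step 9
Reactants: 15 (R)-2-hydroxy-1,2,2-triphenylethyl (3R)-3-[tert-butyl(dimethyl)silyl]oxy-4-methylpent-4-enoate
Product: 16 (3R)-3-[tert-butyl(dimethyl)silyl]oxy-4-methylpent-4-enal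
Conditions: iBu2AlH (2.2 equiv), CH2Cl2, −78 °C; aqueous potassium sodium tartrate
Reagents that add atoms: none
Why: reductive cleavage of the auxiliary ester to the aldehyde (one equivalent of hydride is consumed by the tertiary hydroxyl), with release of the auxiliary diol.

Step 10
Reactants: 16 (3R)-3-[tert-butyl(dimethyl)silyl]oxy-4-methylpent-4-enal
Product: 17 (3S,4S,6R)-6-[tert-butyl(dimethyl)silyl]oxy-3,7-dimethylocta-1,7-dien-4-ol
Conditions: (Z)-crotyl-Bpin, (R)-TRIP (5 mol %), toluene, −30 °C
Reagents that add atoms: (Z)-crotylboronic acid pinacol ester, C/C=C\CB1OC(C)(C)C(C)(C)O1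
Why: phosphoric-acid-catalysed crotylboration through a closed chair transition state, in which the (Z)-boronate gives the syn C5/C6 relation and the catalyst selects the aldehyde face, so C5 and C6 are set together.

Step 11
Reactants: 17 (3S,4S,6R)-6-[tert-butyl(dimethyl)silyl]oxy-3,7-dimethylocta-1,7-dien-4-ol
Product: 18 (3S,4S,6R)-6-[tert-butyl(dimethyl)silyl]oxy-3,7-dimethylocta-1,7-dien-4-yl acetate
Conditions: Ac2O, pyridine, 4-(dimethylamino)pyridine (cat.), CH2Cl2, rt
Reagents that add atoms: acetic anhydride, CC(=O)OC(C)=O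
Why: acylation of the only free hydroxyl installs the C5 acetate of the target before any other hydroxyl is unmasked.

Step 12
Reactants: 18 (3S,4S,6R)-6-[tert-butyl(dimethyl)silyl]oxy-3,7-dimethylocta-1,7-dien-4-yl acetate
Product: 19 (2E,4S,5S,7R)-7-[tert-butyl(dimethyl)silyl]oxy-4,8-dimethyl-1-(4,4,5,5-tetramethyl-1,3,2-dioxaborolan-2-yl)nona-2,8-dien-5-yl acetate
Conditions: allyl-Bpin (3 equiv), second-generation Grubbs catalyst RuCl2(=CHPh)(H2IMes)(PCy3) (5 mol %), CH2Cl2, 40 °C
Reagents that add atoms: allylboronic acid pinacol ester, C=CCB1OC(C)(C)C(C)(C)O1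
Why: cross-metathesis of the monosubstituted alkene (the hindered isopropenyl group next to the silyl ether should stay inert) should give mainly the (E)-allylboronate.

Step 13
Reactants: 11 (1R,2R,5S)-5-methyl-2-[1-(trifluoromethylsulfonyloxy)ethenyl]cyclopent-3-ene-1-carbaldehyde; 19 (2E,4S,5S,7R)-allylboronate
Product: 20 open-chain C16 alcohol (cyclopentenyl enol triflate joined at C15–C16; C7 carries a vinyl group C8=C9 and the full side chain with C5 acetate and C3 OTBS; (7S,16R))
Conditions: (R)-TRIP (10 mol %), 4 Å molecular sieves, toluene, −30 → 0 °C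
Reagents that add atoms: none
Why: catalytic allylboration through a chair transition state, in which the (E)-γ-substituted boronate gives the anti relation between the C16 hydroxyl and the C7 branch and the chiral phosphoric acid selects the aldehyde face, so C16 and C7 are set together.

Step 14
Reactants: 20 open-chain C16 alcohol
Product: 21 C16 triethylsilyl ether of 20
Conditions: Et3SiOTf, 2,6-lutidine, CH2Cl2, −78 °C
Reagents that add atoms: triethylsilyl trifluoromethanesulfonate, CC[Si](CC)(CC)OS(=O)(=O)C(F)(F)F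
Why: silylation of the hindered C16 alcohol, so that the later oxidation at C9 cannot be intercepted as a lactol.

Step 15
Reactants: 21 C16 triethylsilyl ether
Product: 23 C9 primary alcohol (C7–CH2–CH2OH), via trialkylborane 22 (not isolated)
Conditions: disiamylborane (from BH3·THF and 2-methylbut-2-ene), THF, 0 °C; then H2O2, aqueous NaHCO3, 0 °C → rt
Reagents that add atoms: hydrogen peroxide, OO
Why: anti-Markovnikov hydroboration–oxidation, in which the bulky dialkylborane should take the monosubstituted vinyl group in preference to the 1,1-disubstituted, cyclic and triflate-bearing alkenes.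

Step 16
Reactants: 23 C9 primary alcohol
Product: 24 C9 aldehyde (C7–CH2–CHO)
Conditions: Dess–Martin periodinane, NaHCO3, CH2Cl2, 0 °C → rt
Reagents that add atoms: none
Why: buffered Dess–Martin oxidation of the only free hydroxyl to the aldehyde without touching the acetate, the silyl ethers or the enol triflate.

Step 17
Reactants: 24 C9 aldehyde
Product: 25 ring-B allylic alcohol (C9–C10 closed, exocyclic methylene at C10; C9 epimers)
Conditions: CrCl2 (6 equiv), NiCl2 (2 mol %), DMF, rt, high dilution
Reagents that add atoms: none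
Why: intramolecular Nozaki–Hiyama–Kishi reaction, in which the alkenylchromium species formed from the enol triflate adds to the aldehyde and closes the seven-membered ring B at C9–C10 with the exocyclic methylene in place; C9 forms without reliable control and both epimers are carried on.

Step 18
Reactants: 25 ring-B allylic alcohol (C9 epimers)
Product: 26 C9 ketone (2-methylene cycloheptanone in ring B)
Conditions: Dess–Martin periodinane, NaHCO3, CH2Cl2, 0 °C
Reagents that add atoms: none
Why: oxidation of both allylic alcohol epimers converges on one α-methylene ketone, which erases the uncontrolled C9 centre.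

Step 19
Reactants: 26 C9 ketone
Product: 27 (9R) allylic alcohol (C16 OTES, C3 OTBS, C5 OAc)
Conditions: (S)-2-methyl-CBS-oxazaborolidine (0.5 equiv), catecholborane, toluene, −78 °C
Reagents that add atoms: none
Why: Corey–Bakshi–Shibata reduction, in which the alkenyl side (C10) acts as the large group and C8H2 as the small one, so the (S) catalyst should deliver hydride to give the (9R) alcohol under reagent control; the low temperature favours 1,2- over 1,4-reduction.

Step 20
Reactants: 27 (9R) allylic alcohol
Product: 28 target, CNP0151410.1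
Conditions: HF·pyridine, pyridine, THF, 0 °C → rt
Reagents that add atoms: none
Why: buffered fluoride cleavage of the triethylsilyl and tert-butyldimethylsilyl ethers, under conditions that should leave the C5 acetate in place and unmigrated.

Compound list
1 | (R)-but-3-yn-2-ol | C[C@@H](O)C#C | starting material
2 | (R)-4-[tert-butyl(dimethyl)silyl]but-3-yn-2-ol | C[C@@H](O)C#C[Si](C)(C)C(C)(C)C | intermediate
3 | N-[(S)-4-[tert-butyl(dimethyl)silyl]but-3-yn-2-yl]-2-nitrobenzenesulfonohydrazide (carbinol centre inverted; not isolated) | C[C@H](N(N)S(=O)(=O)c1ccccc1[N+](=O)[O-])C#C[Si](C)(C)C(C)(C)C | intermediate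
4 | (S)-[4-[tert-butyl(dimethyl)silyl]but-3-yn-2-yl]diazene (not isolated) | C[C@H](N=N)C#C[Si](C)(C)C(C)(C)C | intermediate
5 | (R)-1-[tert-butyl(dimethyl)silyl]buta-1,2-diene (axial chirality) | CC([H])=[C@]=C([H])[Si](C)(C)C(C)(C)C | intermediate
6 | methyl (E)-4-oxopent-2-enoate | CC(=O)/C=C/C(=O)OC | starting material
7 | titanium enolate with beta-silyl vinyl cation, after C14–C15 bond formation (not isolated) | CC(O[Ti-](Cl)(Cl)(Cl)Cl)=C[C@H](C(=O)OC)[C@@H](C)[C+]=C[Si](C)(C)C(C)(C)C | intermediate
8 | methyl (1S,2S,5R)-2-acetyl-4-[tert-butyl(dimethyl)silyl]-5-methylcyclopent-3-ene-1-carboxylate (acetyl, ester and methyl all-trans) | CC(=O)[C@@H]1C=C([Si](C)(C)C(C)(C)C)[C@H](C)[C@H]1C(=O)OC | intermediate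
9 | methyl (1S,2S,5R)-4-[tert-butyl(dimethyl)silyl]-5-methyl-2-[1-(trifluoromethylsulfonyloxy)ethenyl]cyclopent-3-ene-1-carboxylate | C=C(OS(=O)(=O)C(F)(F)F)[C@@H]1C=C([Si](C)(C)C(C)(C)C)[C@H](C)[C@H]1C(=O)OC | intermediate
10 | methyl (1R,2R,5S)-5-methyl-2-[1-(trifluoromethylsulfonyloxy)ethenyl]cyclopent-3-ene-1-carboxylate | C=C(OS(=O)(=O)C(F)(F)F)[C@@H]1C=C[C@H](C)[C@H]1C(=O)OC | intermediate
11 | (1R,2R,5S)-5-methyl-2-[1-(trifluoromethylsulfonyloxy)ethenyl]cyclopent-3-ene-1-carbaldehyde | C=C(OS(=O)(=O)C(F)(F)F)[C@@H]1C=C[C@H](C)[C@H]1C=O | intermediate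
12 | (R)-2-hydroxy-1,2,2-triphenylethyl acetate | CC(=O)O[C@H](c1ccccc1)C(O)(c1ccccc1)c1ccccc1 | starting material
13 | methacrolein (2-methylprop-2-enal) | CC(=C)C=O | starting material
14 | (R)-2-hydroxy-1,2,2-triphenylethyl (3R)-3-hydroxy-4-methylpent-4-enoate | C=C(C)[C@H](O)CC(=O)O[C@H](c1ccccc1)C(O)(c1ccccc1)c1ccccc1 | intermediate
15 | (R)-2-hydroxy-1,2,2-triphenylethyl (3R)-3-[tert-butyl(dimethyl)silyl]oxy-4-methylpent-4-enoate | C=C(C)[C@H](O[Si](C)(C)C(C)(C)C)CC(=O)O[C@H](c1ccccc1)C(O)(c1ccccc1)c1ccccc1 | intermediate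
16 | (3R)-3-[tert-butyl(dimethyl)silyl]oxy-4-methylpent-4-enal | C=C(C)[C@H](O[Si](C)(C)C(C)(C)C)CC=O | intermediate
17 | (3S,4S,6R)-6-[tert-butyl(dimethyl)silyl]oxy-3,7-dimethylocta-1,7-dien-4-ol | C=C(C)[C@H](O[Si](C)(C)C(C)(C)C)C[C@H](O)[C@@H](C)C=C | intermediate
18 | (3S,4S,6R)-6-[tert-butyl(dimethyl)silyl]oxy-3,7-dimethylocta-1,7-dien-4-yl acetate | C=C(C)[C@H](O[Si](C)(C)C(C)(C)C)C[C@H](OC(C)=O)[C@@H](C)C=C | intermediate
19 | (2E,4S,5S,7R)-7-[tert-butyl(dimethyl)silyl]oxy-4,8-dimethyl-1-(4,4,5,5-tetramethyl-1,3,2-dioxaborolan-2-yl)nona-2,8-dien-5-yl acetate | C=C(C)[C@H](O[Si](C)(C)C(C)(C)C)C[C@H](OC(C)=O)[C@@H](C)/C=C/CB1OC(C)(C)C(C)(C)O1 | intermediate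
20 | open-chain C16 alcohol: C7 vinyl, C10 enol triflate, C5 acetate, C3 OTBS; configuration as in the target at C3, C5, C6, C7, C11, C14, C15, C16 | C=C(C)[C@H](O[Si](C)(C)C(C)(C)C)C[C@H](OC(C)=O)[C@@H](C)[C@H](C=C)[C@@H](O)[C@@H]1[C@@H](C)C=C[C@H]1C(=C)OS(=O)(=O)C(F)(F)F | intermediate
21 | C16 triethylsilyl ether of 20 | C=C(C)[C@H](O[Si](C)(C)C(C)(C)C)C[C@H](OC(C)=O)[C@@H](C)[C@H](C=C)[C@@H](O[Si](CC)(CC)CC)[C@@H]1[C@@H](C)C=C[C@H]1C(=C)OS(=O)(=O)C(F)(F)F | intermediate
22 | C9 bis(3-methylbutan-2-yl)borane from 21 (not isolated) | C=C(C)[C@H](O[Si](C)(C)C(C)(C)C)C[C@H](OC(C)=O)[C@@H](C)[C@H](CCB(C(C)C(C)C)C(C)C(C)C)[C@@H](O[Si](CC)(CC)CC)[C@@H]1[C@@H](C)C=C[C@H]1C(=C)OS(=O)(=O)C(F)(F)F | intermediate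
23 | C9 primary alcohol | C=C(C)[C@H](O[Si](C)(C)C(C)(C)C)C[C@H](OC(C)=O)[C@@H](C)[C@H](CCO)[C@@H](O[Si](CC)(CC)CC)[C@@H]1[C@@H](C)C=C[C@H]1C(=C)OS(=O)(=O)C(F)(F)F | intermediate
24 | C9 aldehyde | C=C(C)[C@H](O[Si](C)(C)C(C)(C)C)C[C@H](OC(C)=O)[C@@H](C)[C@H](CC=O)[C@@H](O[Si](CC)(CC)CC)[C@@H]1[C@@H](C)C=C[C@H]1C(=C)OS(=O)(=O)C(F)(F)F | intermediate
25 | trans-fused bicyclic allylic alcohol, rings A and B closed, C9 epimers | C=C(C)[C@H](O[Si](C)(C)C(C)(C)C)C[C@H](OC(C)=O)[C@@H](C)[C@@H]1CC(O)C(=C)[C@@H]2C=C[C@H](C)[C@H]2[C@@H]1O[Si](CC)(CC)CC | intermediate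
26 | C9 ketone (α-methylene ketone) | C=C(C)[C@H](O[Si](C)(C)C(C)(C)C)C[C@H](OC(C)=O)[C@@H](C)[C@@H]1CC(=O)C(=C)[C@@H]2C=C[C@H](C)[C@H]2[C@@H]1O[Si](CC)(CC)CC | intermediate
27 | (9R) allylic alcohol, C16 OTES, C3 OTBS, C5 OAc | C=C(C)[C@H](O[Si](C)(C)C(C)(C)C)C[C@H](OC(C)=O)[C@@H](C)[C@@H]1C[C@@H](O)C(=C)[C@@H]2C=C[C@H](C)[C@H]2[C@@H]1O[Si](CC)(CC)CC | intermediate
28 | CNP0151410.1 (3R,5S,6S,7S,9R,11R,14S,15R,16R in the labels used here) | C=C(C)[C@H](O)C[C@H](OC(C)=O)[C@@H](C)[C@@H]1C[C@@H](O)C(=C)[C@@H]2C=C[C@H](C)[C@H]2[C@@H]1O | target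

Total step count: 20. Longest linear sequence: 14 steps (steps 1–6 then 13–20; the side-chain branch, steps 7–12 then 13–20, is equally long).

Steps most likely to fail

Step 3 (annulation). Ring closure may be outrun by loss of the silyl group from the vinyl cation, the allene may add beta to the ester, or the enone face may be poorly selected. The fallback is a two-stage annulation that sets out from 6 and comes back at 10. Commercially available (R)-4-(trimethylsilyl)but-3-yn-2-ol would be taken through the protocol of step 2, by way of N-[(S)-4-(trimethylsilyl)but-3-yn-2-yl]-2-nitrobenzenesulfonohydrazide F1 and (S)-[4-(trimethylsilyl)but-3-yn-2-yl]diazene F2 (neither isolated), to (R)-1-(trimethylsilyl)buta-1,2-diene F3. With 6 and TiCl4 at −78 °C the small silyl group is now meant to leave the vinyl cation, which should give the conjugate propargylation product methyl (2S,3R)-3-methyl-2-(2-oxopropyl)pent-4-ynoate F4 with the same anti SE2' transfer to C14. t-BuMe2SiOTf and Et3N should give the more substituted (Z)-silyl enol ether F5. Ph3PAuCl/AgBF4 (monovalent gold) in CH2Cl2/MeOH should then close ring A by a 5-endo-dig Conia-ene-type attack of C11 on the activated alkyne carbon C12, giving methyl (1R,2R,5S)-2-acetyl-5-methylcyclopent-3-ene-1-carboxylate F6, trans at C11/C15 as the less strained arrangement. Triflation of F6 under the conditions of step 4 gives 10.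

Step 13 (fragment union). Facial control may be insufficient in this triply stereodifferentiating allylboration, and any (Z)-boronate carried over from the cross-metathesis erodes the anti relation. The fallback sets out from 18 and 11 and comes back at 20. Cross-metathesis of 18 with (E)-1,4-dibromobut-2-ene (second-generation Grubbs catalyst) should give (2E,4S,5S,7R)-1-bromo-7-[tert-butyl(dimethyl)silyl]oxy-4,8-dimethylnona-2,8-dien-5-yl acetate F7. A Nozaki–Hiyama allylation of 11 with F7 and CrCl2 in THF at 0 °C, with a chiral bis(oxazolinyl)carbazole ligand on chromium, follows. The allylchromium reagent equilibrates to its (E) form and adds through a chair transition state, so the anti relation no longer depends on the alkene geometry of the precursor and the ligand supplies the facial control; nickel is absent, so the enol triflate stays intact. The product is 20.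

Step 17 (ring B closure). Seven-membered ring closure may be slow, with protodemetalation of the alkenylchromium species competing. The fallback sets out from 24 and comes back at 27. Wittig methylenation (Ph3P=CH2, THF, −78 → 0 °C) should give the C7 allyl compound F8. Negishi coupling of the enol triflate with MeZnCl and Pd(PPh3)4 should give the C11 isopropenyl compound F9. Ring-closing metathesis with the second-generation Grubbs catalyst should give the trisubstituted cycloheptene F10 (C9=C10, methyl on C10). m-CPBA should epoxidise this most electron-rich alkene from the β face, which carries only H7 and H11, to give the 9β,10β-epoxide F11. Cp2TiCl (trivalent titanium, from Cp2TiCl2 and Zn) should open the epoxide at the tertiary C10, and β-hydride elimination toward the methyl group should give the exocyclic methylene and the 9β alcohol 27 directly.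

Further compounds
F1 | step 3 | N-[(S)-4-(trimethylsilyl)but-3-yn-2-yl]-2-nitrobenzenesulfonohydrazide (not isolated) | C[C@H](N(N)S(=O)(=O)c1ccccc1[N+](=O)[O-])C#C[Si](C)(C)C
F2 | step 3 | (S)-[4-(trimethylsilyl)but-3-yn-2-yl]diazene (not isolated) | C[C@H](N=N)C#C[Si](C)(C)C
F3 | step 3 | (R)-1-(trimethylsilyl)buta-1,2-diene | CC([H])=[C@]=C([H])[Si](C)(C)C
F4 | step 3 | methyl (2S,3R)-3-methyl-2-(2-oxopropyl)pent-4-ynoate | CC(=O)C[C@H](C(=O)OC)[C@@H](C)C#C
F5 | step 3 | (Z)-tert-butyldimethylsilyl enol ether of F4 (enol double bond C10=C11) | C/C(O[Si](C)(C)C(C)(C)C)=C/[C@H](C(=O)OC)[C@@H](C)C#C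
F6 | step 3 | methyl (1R,2R,5S)-2-acetyl-5-methylcyclopent-3-ene-1-carboxylate | CC(=O)[C@@H]1C=C[C@H](C)[C@H]1C(=O)OC
F7 | step 13 | (2E,4S,5S,7R)-1-bromo-7-[tert-butyl(dimethyl)silyl]oxy-4,8-dimethylnona-2,8-dien-5-yl acetate | C=C(C)[C@H](O[Si](C)(C)C(C)(C)C)C[C@H](OC(C)=O)[C@@H](C)/C=C/CBr
F8 | step 17 | C7 allyl compound (C9=CH2 in place of the aldehyde of 24) | C=C(C)[C@H](O[Si](C)(C)C(C)(C)C)C[C@H](OC(C)=O)[C@@H](C)[C@H](CC=C)[C@@H](O[Si](CC)(CC)CC)[C@@H]1[C@@H](C)C=C[C@H]1C(=C)OS(=O)(=O)C(F)(F)F
F9 | step 17 | C11 isopropenyl compound (methyl in place of the triflate of F8) | C=C(C)[C@H](O[Si](C)(C)C(C)(C)C)C[C@H](OC(C)=O)[C@@H](C)[C@H](CC=C)[C@@H](O[Si](CC)(CC)CC)[C@@H]1[C@@H](C)C=C[C@H]1C(C)=C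
F10 | step 17 | trans-fused bicyclic diene with C9=C10 in ring B and methyl on C10 | C=C(C)[C@H](O[Si](C)(C)C(C)(C)C)C[C@H](OC(C)=O)[C@@H](C)[C@@H]1CC=C(C)[C@@H]2C=C[C@H](C)[C@H]2[C@@H]1O[Si](CC)(CC)CC
F11 | step 17 | 9β,10β-epoxide of F10 | C=C(C)[C@H](O[Si](C)(C)C(C)(C)C)C[C@H](OC(C)=O)[C@@H](C)[C@@H]1C[C@H]3O[C@@]3(C)[C@@H]2C=C[C@H](C)[C@H]2[C@@H]1O[Si](CC)(CC)CC
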